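**Retrosynthetic overview**
1. Target 16 ← bis-silyl ether 15 (fluoride) ← dialdehyde 14 by cutting C3–C4: a SmI2 pinacol ring closure makes ring C and both carbinol centres in one operation.
2. Enabling feature: C3 and C4 of ring C are vicinal cis-carbinol carbons; C4 is benzylic on ring A next to the O1-bearing carbon and C3 is alpha to C2, so both can be aldehyde carbons held six atoms apart by the O1–C2 ether. The C2 aryl group and the peri 5-OMe of ring A steer the chelated coupling.
3. 14 ← diol 13 ← ester–aldehyde 12 ← Mitsunobu O1–C2 etherification (inversion) of salicylaldehyde 8 with (S)-mandelate 11.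
4. 8 ← 5-methoxyresorcinol 1 via bis-MOM ether, two directed ortho-lithiations (C8 prenyl, then C4a formyl), MOM removal and selective 7-O-silylation; 11 ← (S)-4-hydroxymandelic acid 9.
5. Ring order: rings A and B are bought; ring C is the only ring formed, in step 11.

Key step: step 11

Remark: (S)-4-hydroxymandelic acid 9 is assumed to be purchasable in enantiopure form; its carbinol centre is inverted once, in step 8, and becomes C2.

Step 1
Reactants: 1 5-methoxyresorcinol
Product: 2 1-methoxy-3,5-bis(methoxymethoxy)benzene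
Conditions: NaH (2.4 equiv), MOMCl (2.4 equiv), DMF, 0 °C to rt
Reagents that add atoms: chloromethyl methyl ether, COCCl
Why: Williamson-type O-alkylation of both phenoxides installs the two chelating MOM groups that direct the later ortho-lithiations.

Step 2
Reactants: 2 1-methoxy-3,5-bis(methoxymethoxy)benzene
Product: 4 5-methoxy-1,3-bis(methoxymethoxy)-2-(3-methylbut-2-en-1-yl)benzene, via aryllithium 3 (not isolated)
Conditions: n-BuLi, THF, 0 °C to rt; then CuBr·SMe2 (10 mol %), prenyl bromide, −78 °C to rt
Reagents that add atoms: prenyl bromide (1-bromo-3-methylbut-2-ene), CC(C)=CCBr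
Why: Directed ortho-metalation should occur at the one ring position flanked by two MOM ethers, and the aryl-metal is alkylated at the primary carbon of prenyl bromide (SN2).

Step 3
Reactants: 4 5-methoxy-1,3-bis(methoxymethoxy)-2-(3-methylbut-2-en-1-yl)benzene
Product: 6 6-methoxy-2,4-bis(methoxymethoxy)-3-(3-methylbut-2-en-1-yl)benzaldehyde, via aryllithium 5 (not isolated)
Conditions: n-BuLi, TMEDA, THF, −20 to 0 °C; then DMF, 0 °C to rt; H2O
Reagents that add atoms: N,N-dimethylformamide, CN(C)C=O
Why: A second directed ortho-metalation at either of the two equivalent free positions (between OMOM and OMe) followed by formylation with DMF (Bouveault-type aldehyde synthesis) places the formyl group unambiguously.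

Step 4
Reactants: 6 6-methoxy-2,4-bis(methoxymethoxy)-3-(3-methylbut-2-en-1-yl)benzaldehyde
Product: 7 2,4-dihydroxy-6-methoxy-3-(3-methylbut-2-en-1-yl)benzaldehyde
Conditions: HCl (1 M in MeOH), 35 °C
Reagents that add atoms: none
Why: Acid-catalysed acetal exchange with methanol cleaves both MOM ethers under conditions mild enough that the prenyl group should not cyclise onto the flanking phenols.

Step 5
Reactants: 7 2,4-dihydroxy-6-methoxy-3-(3-methylbut-2-en-1-yl)benzaldehyde
Product: 8 4-[(tert-butyldimethylsilyl)oxy]-2-hydroxy-6-methoxy-3-(3-methylbut-2-en-1-yl)benzaldehyde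
Conditions: TBSCl (1.05 equiv), imidazole, CH2Cl2, 0 °C
Reagents that add atoms: tert-butyldimethylsilyl chloride, CC(C)(C)[Si](C)(C)Cl
Why: Selective O-silylation of the more acidic 4-OH (para to the formyl group) is expected because the 2-OH is tied up in a hydrogen bond to the aldehyde.

Step 6
Reactants: 9 (S)-4-hydroxymandelic acid
Product: 10 methyl (S)-4-hydroxymandelate
Conditions: MeI, KHCO3, DMF, rt
Reagents that add atoms: iodomethane, CI
Why: Carboxylate O-alkylation (SN2); bicarbonate deprotonates only the acid, so phenol and carbinol are not methylated and the stereocentre is untouched.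

Step 7
Reactants: 10 methyl (S)-4-hydroxymandelate
Product: 11 methyl (2S)-2-{4-[(tert-butyldimethylsilyl)oxy]phenyl}-2-hydroxyacetate
Conditions: TBSCl (1.05 equiv), imidazole, CH2Cl2, 0 °C
Reagents that add atoms: tert-butyldimethylsilyl chloride, CC(C)(C)[Si](C)(C)Cl
Why: Chemoselective silylation, the phenol reacting much faster than the secondary alpha-hydroxy ester OH.

Step 8
Reactants: 8 4-[(tert-butyldimethylsilyl)oxy]-2-hydroxy-6-methoxy-3-(3-methylbut-2-en-1-yl)benzaldehyde; 11 methyl (2S)-2-{4-[(tert-butyldimethylsilyl)oxy]phenyl}-2-hydroxyacetate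
Product: 12 methyl (2R)-2-{5-[(tert-butyldimethylsilyl)oxy]-2-formyl-3-methoxy-6-(3-methylbut-2-en-1-yl)phenoxy}-2-{4-[(tert-butyldimethylsilyl)oxy]phenyl}acetate
Conditions: PPh3, DIAD, toluene (1 M), 0 °C to rt
Reagents that add atoms: none
Why: Mitsunobu etherification: the acidic chelated phenol displaces the oxyphosphonium of the alpha-hydroxy ester by SN2 with inversion (S to R, the future C2), the ester group disfavouring ionisation, as known for doubly ortho-substituted phenols with alpha-hydroxy esters.

Step 9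
Reactants: 12 methyl (2R)-2-{5-[(tert-butyldimethylsilyl)oxy]-2-formyl-3-methoxy-6-(3-methylbut-2-en-1-yl)phenoxy}-2-{4-[(tert-butyldimethylsilyl)oxy]phenyl}acetate
Product: 13 (2R)-2-{5-[(tert-butyldimethylsilyl)oxy]-2-(hydroxymethyl)-3-methoxy-6-(3-methylbut-2-en-1-yl)phenoxy}-2-{4-[(tert-butyldimethylsilyl)oxy]phenyl}ethan-1-ol
Conditions: i-Bu2AlH (5 equiv), CH2Cl2, −78 to 0 °C; aq. KNaC4H4O6; used crude, no acid
Reagents that add atoms: none
Why: Hydride reduction of ester and aldehyde through non-basic aluminium alkoxides leaves the C2 stereocentre and the aryl silyl ethers intact.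

Step 10
Reactants: 13 (2R)-2-{5-[(tert-butyldimethylsilyl)oxy]-2-(hydroxymethyl)-3-methoxy-6-(3-methylbut-2-en-1-yl)phenoxy}-2-{4-[(tert-butyldimethylsilyl)oxy]phenyl}ethan-1-ol
Product: 14 4-[(tert-butyldimethylsilyl)oxy]-2-[(1R)-1-{4-[(tert-butyldimethylsilyl)oxy]phenyl}-2-oxoethoxy]-6-methoxy-3-(3-methylbut-2-en-1-yl)benzaldehyde
Conditions: Dess–Martin periodinane (2.5 equiv), NaHCO3, CH2Cl2, 0 °C; no chromatography, used at once
Reagents that add atoms: none
Why: Buffered Dess–Martin oxidation of both primary alcohols is non-basic, and the enolisable alpha-aryloxy aldehyde (an O-aryl mandelaldehyde) is taken on crude so that C2 should not epimerise.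

Step 11
Reactants: 14 4-[(tert-butyldimethylsilyl)oxy]-2-[(1R)-1-{4-[(tert-butyldimethylsilyl)oxy]phenyl}-2-oxoethoxy]-6-methoxy-3-(3-methylbut-2-en-1-yl)benzaldehyde
Product: 15 (2R,3S,4S)-7-[(tert-butyldimethylsilyl)oxy]-2-{4-[(tert-butyldimethylsilyl)oxy]phenyl}-5-methoxy-8-(3-methylbut-2-en-1-yl)chromane-3,4-diol
Conditions: SmI2 (3 equiv, 0.1 M in THF), t-BuOH (3 equiv), THF, −78 °C, slow addition of 14 (final 5 mM), then to −20 °C; aq. NaHCO3
Reagents that add atoms: none
Why: SmI2 transfers one electron to the conjugated ring-A aldehyde, the more easily reduced carbonyl, giving a C4 ketyl whose trivalent samarium also binds the C3 aldehyde oxygen; the ketyl carbon adds to the C3 carbonyl carbon and a second SmI2 reduces the resulting oxygen radical to the samarium diolate, which t-BuOH and work-up protonate. The closest known reaction type is the SmI2-mediated intramolecular pinacol coupling of 1,6-dialdehydes to cis-cyclohexane-1,2-diols. Ring C is closed by a 6-exo-trig radical addition to a carbonyl group. C3 and C4 are set as a cis diol by the samarium bridge between the two oxygens; in the half-chair the C2 aryl group stays pseudoequatorial and the C4 oxygen goes pseudoaxial to avoid the peri 5-methoxy group of ring A, which places the C3 oxygen equatorial and trans to the aryl group, that is 2R,3S,4S. The step needs (a) first reduction at the aryl aldehyde and fast cyclisation, so that the alpha-aryloxy aldehyde is not reduced on its own with loss of the aryloxide (secured by the lower reduction potential of the conjugated aldehyde, no HMPA, −78 °C), (b) ring closure over dimerisation (slow addition, high dilution) and (c) an intact C2 centre (crude 14 used at once, no base).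

Step 12
Reactants: 15 (2R,3S,4S)-7-[(tert-butyldimethylsilyl)oxy]-2-{4-[(tert-butyldimethylsilyl)oxy]phenyl}-5-methoxy-8-(3-methylbut-2-en-1-yl)chromane-3,4-diol
Product: 16 5-O-methyl-8-prenylafzelechin-4beta-ol, (2R,3S,4S)-2-(4-hydroxyphenyl)-5-methoxy-8-(3-methylbut-2-en-1-yl)chromane-3,4,7-triol
Conditions: TBAF (2.4 equiv), AcOH (2.4 equiv), THF, 0 °C
Reagents that add atoms: none
Why: Fluoride-mediated cleavage of both aryl silyl ethers; acetic acid keeps the phenols protonated, so the benzylic C4 carbinol and C2 should see neither acid nor free phenoxide and no stereocentre is touched.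

**Compound list**
1 | 5-methoxyresorcinol (5-methoxybenzene-1,3-diol) | COc1cc(O)cc(O)c1 | starting material
2 | 1-methoxy-3,5-bis(methoxymethoxy)benzene | COCOc1cc(OC)cc(OCOC)c1 | intermediate
3 | [4-methoxy-2,6-bis(methoxymethoxy)phenyl]lithium | COCOc1cc(OC)cc(OCOC)c1[Li] | intermediate
4 | 5-methoxy-1,3-bis(methoxymethoxy)-2-(3-methylbut-2-en-1-yl)benzene | COCOc1cc(OC)cc(OCOC)c1CC=C(C)C | intermediate
5 | [6-methoxy-2,4-bis(methoxymethoxy)-3-(3-methylbut-2-en-1-yl)phenyl]lithium | COCOc1cc(OC)c([Li])c(OCOC)c1CC=C(C)C | intermediate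
6 | 6-methoxy-2,4-bis(methoxymethoxy)-3-(3-methylbut-2-en-1-yl)benzaldehyde | COCOc1cc(OC)c(C=O)c(OCOC)c1CC=C(C)C | intermediate
7 | 2,4-dihydroxy-6-methoxy-3-(3-methylbut-2-en-1-yl)benzaldehyde | COc1cc(O)c(CC=C(C)C)c(O)c1C=O | intermediate
8 | 4-[(tert-butyldimethylsilyl)oxy]-2-hydroxy-6-methoxy-3-(3-methylbut-2-en-1-yl)benzaldehyde | COc1cc(O[Si](C)(C)C(C)(C)C)c(CC=C(C)C)c(O)c1C=O | intermediate
9 | (S)-4-hydroxymandelic acid | O=C(O)[C@@H](O)c1ccc(O)cc1 | starting material
10 | methyl (S)-4-hydroxymandelate | COC(=O)[C@@H](O)c1ccc(O)cc1 | intermediate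
11 | methyl (2S)-2-{4-[(tert-butyldimethylsilyl)oxy]phenyl}-2-hydroxyacetate | COC(=O)[C@@H](O)c1ccc(O[Si](C)(C)C(C)(C)C)cc1 | intermediate
12 | methyl (2R)-2-{5-[(tert-butyldimethylsilyl)oxy]-2-formyl-3-methoxy-6-(3-methylbut-2-en-1-yl)phenoxy}-2-{4-[(tert-butyldimethylsilyl)oxy]phenyl}acetate | COc1cc(O[Si](C)(C)C(C)(C)C)c(CC=C(C)C)c(O[C@@H](C(=O)OC)c2ccc(O[Si](C)(C)C(C)(C)C)cc2)c1C=O | intermediate
13 | (2R)-2-{5-[(tert-butyldimethylsilyl)oxy]-2-(hydroxymethyl)-3-methoxy-6-(3-methylbut-2-en-1-yl)phenoxy}-2-{4-[(tert-butyldimethylsilyl)oxy]phenyl}ethan-1-ol | COc1cc(O[Si](C)(C)C(C)(C)C)c(CC=C(C)C)c(O[C@@H](CO)c2ccc(O[Si](C)(C)C(C)(C)C)cc2)c1CO | intermediate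
14 | 4-[(tert-butyldimethylsilyl)oxy]-2-[(1R)-1-{4-[(tert-butyldimethylsilyl)oxy]phenyl}-2-oxoethoxy]-6-methoxy-3-(3-methylbut-2-en-1-yl)benzaldehyde | COc1cc(O[Si](C)(C)C(C)(C)C)c(CC=C(C)C)c(O[C@@H](C=O)c2ccc(O[Si](C)(C)C(C)(C)C)cc2)c1C=O | intermediate
15 | (2R,3S,4S)-7-[(tert-butyldimethylsilyl)oxy]-2-{4-[(tert-butyldimethylsilyl)oxy]phenyl}-5-methoxy-8-(3-methylbut-2-en-1-yl)chromane-3,4-diol | COc1cc(O[Si](C)(C)C(C)(C)C)c(CC=C(C)C)c2c1[C@H](O)[C@H](O)[C@@H](c1ccc(O[Si](C)(C)C(C)(C)C)cc1)O2 | intermediate
16 | 5-O-methyl-8-prenylafzelechin-4beta-ol, (2R,3S,4S)-2-(4-hydroxyphenyl)-5-methoxy-8-(3-methylbut-2-en-1-yl)chromane-3,4,7-triol | COc1cc(O)c(CC=C(C)C)c2c1[C@H](O)[C@H](O)[C@@H](c1ccc(O)cc1)O2 | target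

**Totals**
Total step count: 12. Longest linear sequence: 10 steps (steps 1–5 and 8–12, from 1).

**Steps most likely to fail**

Step 11. What may go wrong: chelate control in the ketyl–carbonyl coupling may be incomplete, so that the ring closes with poor facial selectivity at C4 and the 3,4-trans diol forms alongside 15. The fallback sets out from 14 and comes back at 15. The closure is run as in step 11, but the configuration at C3 and C4 is then set by an oxidation–reduction relay instead of by the coupling. The unseparated mixture of 15 and its C4 epimer (2R,3S,4R)-7-[(tert-butyldimethylsilyl)oxy]-2-{4-[(tert-butyldimethylsilyl)oxy]phenyl}-5-methoxy-8-(3-methylbut-2-en-1-yl)chromane-3,4-diol F1 would be oxidised with MnO2 in CH2Cl2 at the benzylic C4 carbinol only. This should give the 2,3-trans ketol (2R,3R)-7-[(tert-butyldimethylsilyl)oxy]-2-{4-[(tert-butyldimethylsilyl)oxy]phenyl}-3-hydroxy-5-methoxy-8-(3-methylbut-2-en-1-yl)chroman-4-one F2, in which C3, now alpha to the ketone, can settle in the favoured trans arrangement. Reduction with LiB(s-Bu)3H in THF at −78 °C should deliver hydride from the equatorial side, away from the axial hydrogen at C2, giving the axial 4-OH cis to the 3-OH, that is 15.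

Step 8. What may go wrong: SN2 attack by the doubly ortho-substituted, hydrogen-bonded phenol may be slow, so that the oxyphosphonium is consumed by the hydrazide or ionises with erosion of configuration. The fallback sets out from 8 and comes back at 12. It makes the O1–C2 bond by enantioselective carbene O–H insertion, which does not depend on backside attack. Commercial methyl 4-hydroxyphenylacetate would be silylated (TBSCl, imidazole) to methyl 2-{4-[(tert-butyldimethylsilyl)oxy]phenyl}acetate F3. Diazo transfer (4-acetamidobenzenesulfonyl azide, DBU, MeCN) would convert this into methyl 2-diazo-2-{4-[(tert-butyldimethylsilyl)oxy]phenyl}acetate F4. Insertion of the carbene from F4 into the phenol O–H of 8 would use Pd(PhCN)2Cl2 (divalent palladium), a chiral spiro bis(oxazoline) ligand and NaB[3,5-(CF3)2C6H3]4 in CHCl3, a known catalyst class for phenol O–H insertion of alpha-aryl diazoacetates. The ligand enantiomer would be chosen to give the (R)-ether 12.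

Step 2. What may go wrong: lithiation may compete at the positions between OMOM and OMe, giving the regioisomeric prenyl arene. The fallback sets out from 1 and comes back at 7, bypassing steps 1–4. Vilsmeier–Haack formylation of 1 (POCl3, DMF; then H2O) should give 2,4-dihydroxy-6-methoxybenzaldehyde F5. Its more acidic, non-chelated 4-OH would be O-alkylated with tert-butyl 2-methylbut-3-en-2-yl carbonate and Pd(PPh3)4 (zerovalent palladium) in THF, giving 2-hydroxy-6-methoxy-4-[(2-methylbut-3-en-2-yl)oxy]benzaldehyde F6. Aromatic Claisen rearrangement (N,N-diethylaniline, 190 °C) should then move the allyl unit, as a linear prenyl group, to C3 between the two oxygens, the ortho position favoured by bond fixation in the chelated salicylaldehyde, giving 7.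

**Further compounds**
F1 | step 11 | (2R,3S,4R)-7-[(tert-butyldimethylsilyl)oxy]-2-{4-[(tert-butyldimethylsilyl)oxy]phenyl}-5-methoxy-8-(3-methylbut-2-en-1-yl)chromane-3,4-diol | COc1cc(O[Si](C)(C)C(C)(C)C)c(CC=C(C)C)c2c1[C@@H](O)[C@H](O)[C@@H](c1ccc(O[Si](C)(C)C(C)(C)C)cc1)O2
F2 | step 11 | (2R,3R)-7-[(tert-butyldimethylsilyl)oxy]-2-{4-[(tert-butyldimethylsilyl)oxy]phenyl}-3-hydroxy-5-methoxy-8-(3-methylbut-2-en-1-yl)chroman-4-one | COc1cc(O[Si](C)(C)C(C)(C)C)c(CC=C(C)C)c2c1C(=O)[C@H](O)[C@@H](c1ccc(O[Si](C)(C)C(C)(C)C)cc1)O2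
F3 | step 8 | methyl 2-{4-[(tert-butyldimethylsilyl)oxy]phenyl}acetate | COC(=O)Cc1ccc(O[Si](C)(C)C(C)(C)C)cc1
F4 | step 8 | methyl 2-diazo-2-{4-[(tert-butyldimethylsilyl)oxy]phenyl}acetate | COC(=O)C(=[N+]=[N-])c1ccc(O[Si](C)(C)C(C)(C)C)cc1
F5 | step 2 | 2,4-dihydroxy-6-methoxybenzaldehyde | COc1cc(O)cc(O)c1C=O
F6 | step 2 | 2-hydroxy-6-methoxy-4-[(2-methylbut-3-en-2-yl)oxy]benzaldehyde | COc1cc(OC(C)(C)C=C)cc(O)c1C=O
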